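50.0% of the electrophile charged to red can be taken by the protic impurity, one for one, and ochre has the same share; I started from that number.

| setting | midnight | red | ochre |
|---|---|---|---|
| electrophile | 0.21 M | 0.32 M | 0.32 M |
| nucleophile | 0.48 M | 0.480 M | 0.480 M |
| free base | 0.384 M | 0.380 M | 0.500 M |
| protic impurity | 0.16 M | 0.160 M | 0.160 M |
| remark | run made earlier |  |  |
| time |  | 30 h | 30 h |

midnight run (percent of the electrophile charged)

| time / h | electrophile / % | target / % |
|---|---|---|
| 0.500 | 77.1 | 3.0 |
| 1.50 | 54.6 | 4.6 |
| 3.00 | 40.3 | 4.6 |
| 4.00 | 35.3 | 5.2 |
| 6.00 | 27.7 | 4.3 |

(standard deviation of a reading: 0.3 percentage points)

- candidate steps: free base + target -> over-reaction product; acid set free + free base <-> salt of the base; electrophile + protic impurity -> quenched substrate; nucleophile <-> dormant form; electrophile + nucleophile -> acid set free + target; nucleophile + acid set free <-> protonated nucleophile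
- no earlier run changes the charge of free base; that part of a forecast is a guess

* part of the electrophile that has reacted at the end, red
* part of the electrophile that has reacted at the end, ochre
* what raising the concentration of free base from its lowest to its highest value here does to the part of the electrophile that has reacted (changes below 5 percentage points count as none) (it rises / no change / it falls)

From the first midnight reading I took the electrophile lost, subtracted the target, and divided that rate by the mean concentrations over the interval. This gave a quenching rate constant of 3.23 M⁻¹ h⁻¹, a reading with its scatter. When quenching consumes the two species equally, their difference stays constant and [protic impurity]/[electrophile] decays exponentially. I called its time constant the surplus time constant, one over the rate constant times the charged excess of electrophile over impurity: 1.93 h for red and ochre. Midnight's smaller excess gave 6.19 h, longer than red's, so its last reading, at 6.00 h, lay within one such time.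

I drew red accordingly. By quenching the electrophile starts falling at a fractional rate of 0.517 h⁻¹, and the impurity, the limiting reagent of this pair, is half used by 0.784 h. By 9.65 h the ratio is down by a factor of 148, which is the knee. Quenching then levels off with 50.0% of the electrophile quenched, and a slow tail through the nucleophile follows. I committed to more than 50.0% reacted in red and ochre and put no number on the tail. Free base does not enter the time constant, so I guessed no trend.

The forecast gave 78% for red, 78% for ochre and no change, “giving roughly 75–80% reacted, with wide uncertainty”. The flasks gave 64.4% in red and 64.5% in ochre, so the trend was no change, with a change of 0.041 percentage points.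

    free base + target → over-reaction product (k = 0.210 M⁻¹ h⁻¹)
    acid set free + free base ⇌ salt of the base, settled at all times (K = 7.10 M⁻¹)
    electrophile + protic impurity → quenched substrate (k = 3.30 M⁻¹ h⁻¹)
    nucleophile ⇌ dormant form (K = 11.0, k = 1.50 h⁻¹)
    electrophile + nucleophile → acid set free + target (k = 0.220 M⁻¹ h⁻¹)
    nucleophile + acid set free ⇌ protonated nucleophile, settled at all times (K = 83.0 M⁻¹)

In red, quenching was half done by 0.794 h, against my 0.784 h, and by 15.0 h it had 99.9% of its turnover behind it, with 0.0565% of the impurity left. From then until 30.0 h the electrophile fell from 39.9% to 35.6%, and at the end free nucleophile stood at 7.02% of its charge beside 0.379 M of dormant form, a half-life of 93 h for the electrophile by the making of target from electrophile and nucleophile. In the neighbour charged with 1.9 M of nucleophile, my read rate constant and the surplus left at 30.0 h give a surplus time constant of 8.16 h, longer than the 1.93 h of red's charge, and 0.0642% of its impurity still stood.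

The readings were computed from invented constants, and the scatter is random.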